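At early times the flow out of intermediate A splits: part goes to target, part to intermediate B, and both rates carry the same c(A). So I divided one rate by the other, and c(A) and time dropped out:

c(target) / c(intermediate B) = k(A → target) / k(A → B)

| flask | starting material | temperature | time |
|---|---|---|---|
| north-west | 0.013 M | −25 °C | 30 s |
| south-west | 0.013 M | 0 °C | 30 s |
| west | 0.013 M | 25 °C | 30 s |

- the flask that comes out highest in amount of target, in percent of the starting material charged, or "all alike" when all lie within 1.5 percentage points (north-west / south-west / west / all alike)
- target at the end, in percent of the starting material charged, north-west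
- target at the end, in percent of the starting material charged, south-west
- target at the end, in percent of the starting material charged, west

- the constants hold at 25 °C; other temperatures follow from the activation energies and enthalpies

    starting material → intermediate A (k1 = 0.0946 s⁻¹, Ea1 = 88.0 kJ mol⁻¹)
    starting material ⇌ intermediate C (K2 = 1.5, k2 = 1.54 s⁻¹, Ea2 = 77.0 kJ mol⁻¹, ΔH2 = 14.0 kJ mol⁻¹)
    intermediate E ⇌ intermediate A (K3 = 2.9, k3 = 0.111 s⁻¹, Ea3 = 86.0 kJ mol⁻¹, ΔH3 = −22.0 kJ mol⁻¹)
    intermediate A ⇌ intermediate B (K4 = 2.2, k4 = 0.759 s⁻¹, Ea4 = 62.0 kJ mol⁻¹, ΔH4 = −69.0 kJ mol⁻¹)
    intermediate A → target (k5 = 0.0499 s⁻¹, Ea5 = 75.0 kJ mol⁻¹)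
    target ⇌ isomer of the product (K6 = 0.682, k6 = 0.0394 s⁻¹, Ea6 = 80.0 kJ mol⁻¹, ΔH6 = −8.00 kJ mol⁻¹)
    intermediate D → intermediate E (k7 = 0.0860 s⁻¹, Ea7 = 67.0 kJ mol⁻¹)
    intermediate C ⇌ intermediate D (K8 = 0.20, k8 = 0.0106 s⁻¹, Ea8 = 91.0 kJ mol⁻¹, ΔH8 = −5.00 kJ mol⁻¹)
    (constants at 25 °C)

I called the right side, taken at a flask's temperature, the branch ratio (a selectivity factor). It came to 0.0407 in south-west and 0.0229 in north-west. The branch ratio turns a c(intermediate B) into a c(target), as long as B gives back little and target stays target.

I built west up by hand, starting with starting material → A → target alone, using the formula for consecutive first-order steps: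

target at the end: 59.2 %

Next I added intermediate C. Its balance with starting material relaxes far faster than the step to A, so the pair feeds A at a reduced constant:

feed 0.0378 s⁻¹, target 37.3 %

Then I added intermediate B. In west it gives back at 0.345 s⁻¹, much faster than the flask's time scale, so the branch ratio does not apply there. A and B act as one pool instead:

drain 0.0156 s⁻¹, target plus isomer 16.0 %

Last came the isomer. I assumed a mean age for target of a third of the time and let it relax toward its balance with the isomer:

share still target 0.748, target in west 12.0 %

The branch ratio does apply in south-west. There B gives back at 0.00274 s⁻¹, slow against the time. I took the feed as 0.00194 s⁻¹. With A's exit to B at 0.0769 s⁻¹, I let the flow reach target one A lifetime late: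

target in south-west 0.134 %

In north-west the step to A runs at 7.40 × 10⁻⁵ s⁻¹ and the step to target at 1.12 × 10⁻⁴ s⁻¹. In this reckoning target grows with the square of time, to <0.001 %. My reckoning put west highest.

The forecast also named west. It gave <0.001 % for north-west, 0.16 % for south-west (range 0.1 % to 0.3 %) and 10.5 % for west (range 8.5 % to 12.5 %). Its ground for the cold flasks was that "The high activation energies slow every step sharply on cooling, and the exothermic A ⇌ B equilibrium increasingly traps A as B". My west figure stood above its value, and my south-west figure below its value.

The simulation put west highest, with 0 % in north-west, 0.163 % in south-west and 12.3 % in west. With the backward run from B to A struck out, south-west still gave 0.161 %. South-west read 3.98 % of B at 30.0 s, and the branch ratio turns that into 0.162 % of target. North-west, left for 300 s, read 0.854 % of B, and its branch ratio turns that into 0.0196 %, against a simulated 0.0194 %.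

The numbers of this flask are those of an exercise; what happens was integrated by code.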